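The diene is cut at its central C–C single bond into a vinyl bromo-oxane (ring A) and an alkenylboronate bromohydrin (ring B), joined by an oxidative Heck reaction. Ring A (O1, gem-dimethyl C2, bromine-bearing C3, C4, C5, carbinol C6) is made by an anodic decarboxylative [4+2] annulation: the O1–C6–C5–C4 chain, stored as (S)-lavender lactone, gives a C4 radical that bonds to C3 of 1-bromo-2-methylpropene, and O1 then closes on the cationic gem-dimethyl carbon C2. The step exploits the 1,4-relationship of O1 and C4 and the cation-stabilising C2 next to bromine-bearing C3. Ring B comes from limonene-1,2-diol by cyclic-sulfate inversion.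

Key step: step 3

Remark: ring A is numbered as in compound 6 (O1, C2 gem-dimethyl, C3 CHBr, C4, C5, C6 carbinol carbon), ring B is the cyclohexane, and (S)-linalool and (1S,2S,4R)-limonene-1,2-diol are taken as commercial single enantiomers.

Step 1
Reactants: 1 (S)-(+)-linalool [(3S)-3,7-dimethylocta-1,6-dien-3-ol]
Product: 2 (5S)-5-ethenyl-5-methyloxolan-2-ol (lactol, both anomers)
Conditions: O3 (1.0 equiv, Sudan Red 7B end point), CH2Cl2, −78 °C; then Me2S, −78 °C to rt
Reagents that add atoms: ozone, [O-][O+]=O
Why: Chemoselective ozonolysis with reductive work-up cleaves the electron-rich trisubstituted alkene in preference to the vinyl group, and the resulting 4-hydroxy aldehyde closes to lactol 2 with the (S) carbinol centre of 1 untouched.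

Step 2
Reactants: 2 (5S)-5-ethenyl-5-methyloxolan-2-ol
Product: 3 (5S)-5-ethenyl-5-methyloxolan-2-one ((S)-lavender lactone)
Conditions: TEMPO (cat.), PhI(OAc)2, CH2Cl2, rt
Reagents that add atoms: none
Why: TEMPO/PhI(OAc)2 (oxoammonium) oxidation of the lactol to the γ-lactone, which neither forms nor touches a stereocentre.

Step 3
Reactants: 3 (5S)-5-ethenyl-5-methyloxolan-2-one; 4 1-bromo-2-methylprop-1-ene
Product: 6 (3R,6S)-3-bromo-6-ethenyl-2,2,6-trimethyloxane, via tetrabutylammonium carboxylate 5 (not isolated)
Conditions: Bu4NOH (1.0 equiv), MeOH, rt, then evaporation; 4 (15 equiv), H2O (2 equiv), MeCN, Pt anode, Pt cathode, undivided cell, constant current, 0 °C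
Reagents that add atoms: none
Why: Proposed new method: Kolbe-type anodic oxidation of carboxylate 5 expels CO2 and leaves the primary C4 radical, which adds to the CHBr carbon of 4 (C3–C4 bond), and the tertiary β-bromoalkyl radical at C2 is oxidised at the anode to a bromine-bridged cation that the C6 hydroxyl captures at C2 (O1–C2 bond), so that the bromine arrives on the two-carbon partner in a formal [4+2] annulation. The closest known reaction types are Kolbe electrolysis in the presence of olefins with Hofer–Moest radical–polar crossover of the adduct radical, and bromonium-terminated etherification of 5-hydroxyalkenes. Ring A closes in the 6-endo mode by anti opening of the bromonium ion at its gem-dimethyl carbon; if the β-bromoalkyl radical loses a bromine atom before oxidation, anodically regenerated bromine should re-add to the trisubstituted alkene so formed and reach the same bromonium ion. C3 is the only new stereocentre: the chair-like closure puts bromine equatorial, but methyl and vinyl on C6 differ little in size, so 6 and its C3 epimer are both expected and 6 is to be isolated by chromatography. The step needs radical attack at the CHBr terminus (secured by the gem-dimethyl substitution of the other alkene carbon and the tertiary radical it leaves) and oxygen attack at C2 rather than five-ring closure at C3 or solvent capture (secured by Markovnikov opening of the bromonium ion and by non-nucleophilic acetonitrile).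

Step 4
Reactants: 7 (1S,2S,4R)-1-methyl-4-(prop-1-en-2-yl)cyclohexane-1,2-diol (limonene-1,2-diol, trans diol)
Product: 8 1-[(1R,3S,4S)-3,4-dihydroxy-4-methylcyclohexyl]ethan-1-one
Conditions: O3, CH2Cl2/MeOH, −78 °C; then Me2S, −78 °C to rt
Reagents that add atoms: ozone, [O-][O+]=O
Why: Ozonolysis of the 1,1-disubstituted isopropenyl alkene with reductive work-up gives the methyl ketone, the diol being inert and all three stereocentres carried over.

Step 5
Reactants: 8 1-[(1R,3S,4S)-3,4-dihydroxy-4-methylcyclohexyl]ethan-1-one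
Product: 10 1-[(3aS,5R,7aS)-7a-methyl-2,2-dioxohexahydro-1,3,2-benzodioxathiol-5-yl]ethan-1-one (trans-fused cyclic sulfate), via cyclic sulfite 9 (not isolated)
Conditions: SOCl2, Et3N, CH2Cl2, 0 °C; then RuCl3 hydrate (cat.), NaIO4, MeCN/H2O, 0 °C
Reagents that add atoms: thionyl chloride, O=S(Cl)Cl; sodium periodate, [Na+].[O-]I(=O)(=O)=O
Why: Cyclic sulfate formation (cyclic sulfite from SOCl2, then RuO4-catalysed oxidation at sulfur) engages the trans diol in its diequatorial chair with retention at both carbinol carbons.

Step 6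
Reactants: 10 1-[(3aS,5R,7aS)-7a-methyl-2,2-dioxohexahydro-1,3,2-benzodioxathiol-5-yl]ethan-1-one
Product: 12 1-[(1R,3R,4S)-3-bromo-4-hydroxy-4-methylcyclohexyl]ethan-1-one, via lithium sulfate monoester 11 (not isolated)
Conditions: LiBr, THF, 50 °C; then H2SO4 (cat.), H2O (2 equiv), THF, rt
Reagents that add atoms: lithium bromide, [Li+].[Br-]
Why: SN2 opening of the cyclic sulfate by bromide at the secondary carbon inverts that centre (S to R) so that bromine ends cis to the tertiary oxygen, and acid hydrolysis of the tertiary sulfate monoester by S–O cleavage frees the alcohol with retention; the acetyl-bearing centre is epimerisable but its required configuration is the thermodynamic, all-equatorial one.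

Step 7
Reactants: 12 1-[(1R,3R,4S)-3-bromo-4-hydroxy-4-methylcyclohexyl]ethan-1-one; 13 bis(4,4,5,5-tetramethyl-1,3,2-dioxaborolan-2-yl)methane
Product: 15 (1S,2R,4R)-2-bromo-1-methyl-4-[(1E)-1-(4,4,5,5-tetramethyl-1,3,2-dioxaborolan-2-yl)prop-1-en-2-yl]cyclohexan-1-ol, via lithiated diborylmethane 14 (not isolated)
Conditions: 13 (2.4 equiv), lithium 2,2,6,6-tetramethylpiperidide (LiTMP, 2.3 equiv), THF, 0 °C; then 12, −78 °C to rt
Reagents that add atoms: none
Why: Boron-Wittig olefination: the α-boryl carbanion adds to the methyl ketone and syn elimination of the boron–oxygen unit leaves the remaining boryl group anti to the bulkier ring, which sets the E geometry of the trisubstituted alkenylboronate, one equivalent of reagent being spent on the hydroxyl and no stereocentre being touched.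

Step 8
Reactants: 15 (1S,2R,4R)-2-bromo-1-methyl-4-[(1E)-1-(4,4,5,5-tetramethyl-1,3,2-dioxaborolan-2-yl)prop-1-en-2-yl]cyclohexan-1-ol; 6 (3R,6S)-3-bromo-6-ethenyl-2,2,6-trimethyloxane
Product: 16 (1S,2R,4R)-2-bromo-4-[(2E,4E)-5-[(2S,5R)-5-bromo-2,6,6-trimethyloxan-2-yl]penta-2,4-dien-2-yl]-1-methylcyclohexan-1-ol (CNP0199463.1)
Conditions: Pd(OAc)2 (cat.), 2,9-dimethyl-1,10-phenanthroline (cat.), O2 (1 atm), DMA, 40 °C
Reagents that add atoms: none
Why: Oxidative Heck (boron-Heck) reaction: transmetallation of 15 to divalent palladium, insertion of the terminal alkene of 6 at its CH2 carbon and β-hydride elimination from the only available position should give the E,E-diene, O2 reoxidises zerovalent palladium, and the base-free medium leaves both bromides and the cis-bromohydrin intact with no stereocentre formed.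

Compound list
1 | (S)-(+)-linalool, (3S)-3,7-dimethylocta-1,6-dien-3-ol | C=C[C@@](C)(O)CCC=C(C)C | starting material
2 | (5S)-5-ethenyl-5-methyloxolan-2-ol (lactol, both anomers) | C=C[C@]1(C)CCC(O)O1 | intermediate
3 | (5S)-5-ethenyl-5-methyloxolan-2-one ((S)-lavender lactone) | C=C[C@]1(C)CCC(=O)O1 | intermediate
4 | 1-bromo-2-methylprop-1-ene | CC(C)=CBr | starting material
5 | tetrabutylammonium (4S)-4-hydroxy-4-methylhex-5-enoate | C=C[C@@](C)(O)CCC(=O)[O-].CCCC[N+](CCCC)(CCCC)CCCC | intermediate
6 | (3R,6S)-3-bromo-6-ethenyl-2,2,6-trimethyloxane | C=C[C@]1(C)CC[C@@H](Br)C(C)(C)O1 | intermediate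
7 | (1S,2S,4R)-1-methyl-4-(prop-1-en-2-yl)cyclohexane-1,2-diol | CC(=C)[C@@H]1CC[C@](C)(O)[C@@H](O)C1 | starting material
8 | 1-[(1R,3S,4S)-3,4-dihydroxy-4-methylcyclohexyl]ethan-1-one | CC(=O)[C@@H]1CC[C@](C)(O)[C@@H](O)C1 | intermediate
9 | 1-[(3aS,5R,7aS)-7a-methyl-2-oxohexahydro-1,3,2-benzodioxathiol-5-yl]ethan-1-one (cyclic sulfite, both sulfur epimers) | CC(=O)[C@@H]1CC[C@]2(C)OS(=O)O[C@H]2C1 | intermediate
10 | 1-[(3aS,5R,7aS)-7a-methyl-2,2-dioxohexahydro-1,3,2-benzodioxathiol-5-yl]ethan-1-one (trans-fused cyclic sulfate) | CC(=O)[C@@H]1CC[C@]2(C)OS(=O)(=O)O[C@H]2C1 | intermediate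
11 | lithium (1S,2R,4R)-4-acetyl-2-bromo-1-methylcyclohexyl sulfate | CC(=O)[C@@H]1CC[C@](C)(OS(=O)(=O)[O-])[C@H](Br)C1.[Li+] | intermediate
12 | 1-[(1R,3R,4S)-3-bromo-4-hydroxy-4-methylcyclohexyl]ethan-1-one | CC(=O)[C@@H]1CC[C@](C)(O)[C@H](Br)C1 | intermediate
13 | bis(4,4,5,5-tetramethyl-1,3,2-dioxaborolan-2-yl)methane | CC1(C)OB(CB2OC(C)(C)C(C)(C)O2)OC1(C)C | starting material
14 | [bis(4,4,5,5-tetramethyl-1,3,2-dioxaborolan-2-yl)methyl]lithium | [Li]C(B1OC(C)(C)C(C)(C)O1)B1OC(C)(C)C(C)(C)O1 | intermediate
15 | (1S,2R,4R)-2-bromo-1-methyl-4-[(1E)-1-(4,4,5,5-tetramethyl-1,3,2-dioxaborolan-2-yl)prop-1-en-2-yl]cyclohexan-1-ol | C/C(=C\B1OC(C)(C)C(C)(C)O1)[C@@H]1CC[C@](C)(O)[C@H](Br)C1 | intermediate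
16 | (1S,2R,4R)-2-bromo-4-[(2E,4E)-5-[(2S,5R)-5-bromo-2,6,6-trimethyloxan-2-yl]penta-2,4-dien-2-yl]-1-methylcyclohexan-1-ol | C/C(=C\C=C\[C@]1(C)CC[C@@H](Br)C(C)(C)O1)[C@@H]1CC[C@](C)(O)[C@H](Br)C1 | target

Total step count: 8.
Longest linear sequence: 5 steps (steps 4, 5, 6, 7 and 8, from 7 to 16).

Steps most likely to fail

Step 3 (Proposed new method). The nucleophilic primary radical may add only slowly to the hindered bromoalkene, so that Kolbe dimerisation, hydrogen abstraction or over-oxidation take over, and the closure has poor facial selectivity at C3. The fallback uses known chemistry, sets out from 1 and comes back to the route at 6: bromonium-induced 6-endo etherification of 1 with 2,4,4,6-tetrabromocyclohexa-2,5-dienone in MeNO2 at 0 °C, then chromatographic separation of 6 from its C3 epimer and the five-ring isomers. No new compound is made on the way (F0). The unwanted epimer can be returned to 1 with zinc dust in ethanol (reductive elimination of the β-bromo ether).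

Step 6. Substitution may be slow because bromide has to enter 1,3-syn-axial to the acetyl group of the trans-fused chair, so that elimination or ionisation at the tertiary sulfate competes. The fallback sets out from 10 and comes back at 12. It relays the stereochemistry through the epimerisable acetyl-bearing carbon. DBU (cat.) in CH2Cl2 should equilibrate 10 to 1-[(3aS,5S,7aS)-7a-methyl-2,2-dioxohexahydro-1,3,2-benzodioxathiol-5-yl]ethan-1-one F1, in which acetyl is equatorial. LiBr in THF then opens the unhindered sulfate to lithium (1S,2R,4S)-4-acetyl-2-bromo-1-methylcyclohexyl sulfate F2. Aqueous H2SO4 in THF gives 1-[(1S,3R,4S)-3-bromo-4-hydroxy-4-methylcyclohexyl]ethan-1-one F3. K2CO3 in MeOH equilibrates the acetyl-bearing carbon to the all-equatorial isomer 12.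

Step 8. Insertion into the hindered alkene of 6 may be sluggish, with homocoupling or protodeboronation of 15. The fallback sets out from 15 and comes back at 16. Iododeboronation with N-iodosuccinimide in MeCN at rt (retention of alkene geometry) gives (1S,2R,4R)-2-bromo-4-[(1E)-1-iodoprop-1-en-2-yl]-1-methylcyclohexan-1-ol F4. A Heck reaction of F4 with 6 under phase-transfer conditions (Pd(OAc)2, Bu4NCl, NaHCO3, DMF, 50 °C) then gives 16.

Further compounds
F0 | step 3 | none | none
F1 | step 6 | 1-[(3aS,5S,7aS)-7a-methyl-2,2-dioxohexahydro-1,3,2-benzodioxathiol-5-yl]ethan-1-one | CC(=O)[C@H]1CC[C@]2(C)OS(=O)(=O)O[C@H]2C1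
F2 | step 6 | lithium (1S,2R,4S)-4-acetyl-2-bromo-1-methylcyclohexyl sulfate | CC(=O)[C@H]1CC[C@](C)(OS(=O)(=O)[O-])[C@H](Br)C1.[Li+]
F3 | step 6 | 1-[(1S,3R,4S)-3-bromo-4-hydroxy-4-methylcyclohexyl]ethan-1-one | CC(=O)[C@H]1CC[C@](C)(O)[C@H](Br)C1
F4 | step 8 | (1S,2R,4R)-2-bromo-4-[(1E)-1-iodoprop-1-en-2-yl]-1-methylcyclohexan-1-ol | C/C(=C\I)[C@@H]1CC[C@](C)(O)[C@H](Br)C1
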